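## Retrosynthetic overview

1. Target 25 ⇐ removal of three O‑benzyl groups from 24 ⇐ Suzuki coupling across the central 6',6''‑bond of bromonaphthol 15 (5,8'‑linked half) and aryl chloride 22 (1'',5'''‑linked half).
2. Every ring comes from a polyketide‑type 1,5‑diketone (2‑acetylphenylacetones 4 and 19, both from 2',6'‑dihydroxyacetophenone 1): aldol aromatisation gives the naphthalenes, transamination with imine closure gives the isoquinoline.
3. C3 is set by an (R)‑selective transaminase in the ring‑closing cascade, C1 by a trans‑selective imine reduction; the resulting bromide 8 serves both halves.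
4. The 5,8'‑half joins para‑bromonaphthol 12 to the boronate of 8. In the 1'',5'''‑half the naphthalene is built onto the isoquinoline: α‑arylation of diketone 19 with 8, then aldol aromatisation.
5. Ring order: isoquinoline (6, 7) → naphthalene of the 5,8'‑half (10) → naphthalene of the 1'',5'''‑half (22, formed together with its biaryl bond).

Assumption: the SMILES fixes only the four stereocentres (1R,3R in both tetrahydroisoquinolines) and no biaryl axis; only the C1''–C5''' axis should be rotationally stable, so 22 forms as two atropo‑diastereomers, which are separated by chromatography, and either is taken on.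

Locants: isoquinoline 1–8 and naphthalene 1'–8' in the 5,8'‑linked half; naphthalene 1''–8'' and isoquinoline 1'''–8''' in the other half.

## Route

Step 1
Reactants: 1 1-(2,6-dihydroxyphenyl)ethan-1-one
Product: 2 1-[2-(benzyloxy)-6-hydroxyphenyl]ethan-1-one
Conditions: BnBr (1.05 equiv), K2CO3, acetone, reflux
Reagents that add atoms: benzyl bromide BrCc1ccccc1
Why: Williamson ether synthesis that stops at the mono‑ether because the remaining OH is locked in the chelate with the acetyl C=O; no stereocentre.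

Step 2
Reactants: 2 1-[2-(benzyloxy)-6-hydroxyphenyl]ethan-1-one
Product: 3 2-acetyl-3-(benzyloxy)phenyl trifluoromethanesulfonate
Conditions: Tf2O (1.2 equiv), pyridine, CH2Cl2, 0 °C
Reagents that add atoms: trifluoromethanesulfonic anhydride O=S(=O)(OS(=O)(=O)C(F)(F)F)C(F)(F)F
Why: O‑sulfonylation (triflation) of the chelated phenol turns the second oxygen into a cross‑coupling leaving group; no stereocentre.

Step 3
Reactants: 3 2-acetyl-3-(benzyloxy)phenyl trifluoromethanesulfonate
Product: 4 1-[2-acetyl-3-(benzyloxy)phenyl]propan-2-one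
Conditions: isopropenyl acetate (1.5 equiv), Bu3SnOMe (1.5 equiv), PdCl2(PPh3)2 (5 mol %), LiCl (3 equiv), toluene/DMF 4:1, 100 °C
Reagents that add atoms: isopropenyl acetate CC(=C)OC(C)=O
Why: Kosugi–Migita acetonylation, a Stille‑type coupling of the tin enolate made in the flask (established for aryl bromides; the triflate is engaged with LiCl as in Stille couplings), chosen because its neutral medium keeps the base‑sensitive 1,5‑diketone from cyclising; no stereocentre.

Step 4
Reactants: 4 1-[2-acetyl-3-(benzyloxy)phenyl]propan-2-one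
Product: 6 (3R)-8-(benzyloxy)-1,3-dimethyl-3,4-dihydroisoquinoline, via amino ketone 5 (not isolated)
Conditions: (R)-selective ω-transaminase (ATA-117 type, Arthrobacter sp.), pyridoxal 5'-phosphate (1 mM), i-PrNH2 (1 M), phosphate buffer pH 8.0/DMSO 4:1, 35 °C, N2
Reagents that add atoms: isopropylamine CC(C)N
Why: ω‑Transaminase reductive amination with spontaneous aza‑cyclisation (known for 1,5‑diketones giving cyclic imines): the enzyme aminates only the unhindered benzyl methyl ketone and delivers nitrogen to one face, setting C3 as R (ArCH2 in the large pocket, CH3 in the small one), and amine 5 condenses at once with the ortho acetyl group to the six‑membered ketimine, which also pulls the equilibrium.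

Step 5
Reactants: 6 (3R)-8-(benzyloxy)-1,3-dimethyl-3,4-dihydroisoquinoline
Product: 7 (1R,3R)-8-(benzyloxy)-1,3-dimethyl-1,2,3,4-tetrahydroisoquinoline
Conditions: AlMe3 (3 equiv), THF, −78 °C; then LiAlH4 (3 equiv), −78 → −20 °C; quench H2O
Reagents that add atoms: none
Why: Diastereoselective hydride reduction of the cyclic ketimine, in which hydride enters cis to the C3 methyl of the AlMe3‑bound imine and so sets C1 as R (1,3‑trans; the known trans‑selective LiAlH4/AlMe3 reduction of 1,3‑dimethyl‑3,4‑dihydroisoquinolines, whereas NaBH4 gives cis); the minor cis isomer is removed by chromatography.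

Step 6
Reactants: 7 (1R,3R)-8-(benzyloxy)-1,3-dimethyl-1,2,3,4-tetrahydroisoquinoline
Product: 8 (1R,3R)-8-(benzyloxy)-5-bromo-1,3-dimethyl-1,2,3,4-tetrahydroisoquinoline
Conditions: Br2 (1.05 equiv), NaOAc (1.5 equiv), AcOH, 20 °C
Reagents that add atoms: bromine BrBr
Why: Electrophilic aromatic bromination para to the benzyloxy group (C5), with the amine held as its ammonium salt in AcOH so that nitrogen is not oxidised; stereocentres untouched.

Step 7
Reactants: 4 1-[2-acetyl-3-(benzyloxy)phenyl]propan-2-one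
Product: 10 1-(benzyloxy)-8-methoxy-6-methylnaphthalene, via naphthol 9 (not isolated)
Conditions: KOtBu (1.2 equiv), THF, 0 → 20 °C; then MeI (1.5 equiv), DMF, 0 → 20 °C
Reagents that add atoms: iodomethane CI
Why: Base‑induced intramolecular aldol condensation and aromatisation of the 1,5‑diketone (the enolate of the aryl methyl ketone adds to the unhindered methyl ketone, as known for 2‑acetylphenylacetones giving 3‑methyl‑1‑naphthols), then Williamson methylation of the naphthoxide in the same flask, which places OMe on the new ring; no stereocentre.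

Step 8
Reactants: 10 1-(benzyloxy)-8-methoxy-6-methylnaphthalene
Product: 11 8-methoxy-6-methylnaphthalen-1-ol
Conditions: H2 (1 atm), 10% Pd/C, EtOAc/MeOH, 20 °C
Reagents that add atoms: none
Why: Hydrogenolysis of the benzyl ether frees the hydroxyl that will direct the next two substitutions; the methyl ether and the naphthalene are inert under these conditions.

Step 9
Reactants: 11 8-methoxy-6-methylnaphthalen-1-ol
Product: 12 4-bromo-8-methoxy-6-methylnaphthalen-1-ol
Conditions: NBS (1.0 equiv), MeCN, −20 °C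
Reagents that add atoms: N-bromosuccinimide O=C1CCC(=O)N1Br
Why: Electrophilic aromatic bromination directed by the free OH, which outranks OMe, with NBS in MeCN para‑selective, so bromine enters C4 (the later 8'‑position).

Step 10
Reactants: 8 (1R,3R)-8-(benzyloxy)-5-bromo-1,3-dimethyl-1,2,3,4-tetrahydroisoquinoline; 12 4-bromo-8-methoxy-6-methylnaphthalen-1-ol
Product: 14 4-[(1R,3R)-8-(benzyloxy)-1,3-dimethyl-1,2,3,4-tetrahydroisoquinolin-5-yl]-8-methoxy-6-methylnaphthalen-1-ol, via boronate 13 (not isolated)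
Conditions: 8, B2pin2 (1.05 equiv), KOAc, PdCl2(dppf) (5 mol %), 1,4-dioxane, 90 °C; then 12, Pd(OAc)2/SPhos (5/10 mol %), K3PO4, H2O, 90 °C
Reagents that add atoms: bis(pinacolato)diboron CC1(C)OB(OC1(C)C)B1OC(C)(C)C(C)(C)O1 (its atoms stay in 13 only, none in 14)
Why: One‑pot Miyaura borylation and Suzuki–Miyaura coupling joins C5 of the isoquinoline to C4 of the naphthol; free OH and hindered NH are tolerated under aqueous phosphate, no stereocentre is touched, and the new 5,8'‑axis (flanked only by CH2, H and a peri H) rotates freely.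

Step 11
Reactants: 14 4-[(1R,3R)-8-(benzyloxy)-1,3-dimethyl-1,2,3,4-tetrahydroisoquinolin-5-yl]-8-methoxy-6-methylnaphthalen-1-ol
Product: 15 4-[(1R,3R)-8-(benzyloxy)-1,3-dimethyl-1,2,3,4-tetrahydroisoquinolin-5-yl]-2-bromo-8-methoxy-6-methylnaphthalen-1-ol
Conditions: TFA (1.1 equiv), then NBS (1.0 equiv), CH2Cl2/MeCN, −40 → 0 °C
Reagents that add atoms: N-bromosuccinimide O=C1CCC(=O)N1Br
Why: Electrophilic aromatic bromination of the para‑blocked naphthol can only go ortho to the free OH (C2, the 6'‑position), the most activated site of the molecule, while the amine is masked as its trifluoroacetate salt.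

Step 12
Reactants: 1 1-(2,6-dihydroxyphenyl)ethan-1-one
Product: 16 1-(3-chloro-2,6-dihydroxyphenyl)ethan-1-one
Conditions: NCS (1.0 equiv), MeCN, 0 → 20 °C
Reagents that add atoms: N-chlorosuccinimide O=C1CCC(=O)N1Cl
Why: Electrophilic aromatic chlorination; the two activated positions of the symmetric diol are equivalent, so a single mono‑chloride forms and stoichiometry limits dichlorination.

Step 13
Reactants: 16 1-(3-chloro-2,6-dihydroxyphenyl)ethan-1-one
Product: 17 2-acetyl-4-chloro-3-hydroxyphenyl trifluoromethanesulfonate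
Conditions: Tf2O (1.05 equiv), pyridine (2 equiv), CH2Cl2, −78 → −20 °C
Reagents that add atoms: trifluoromethanesulfonic anhydride O=S(=O)(OS(=O)(=O)C(F)(F)F)C(F)(F)F
Why: Regioselective O‑sulfonylation: the chlorine‑flanked hydroxyl is the more acidic one, holds the chelate to C=O, and is the more hindered and less nucleophilic, so triflation should take the other hydroxyl (constitution checked by HMBC/NOE).

Step 14
Reactants: 17 2-acetyl-4-chloro-3-hydroxyphenyl trifluoromethanesulfonate
Product: 18 2-acetyl-3-(benzyloxy)-4-chlorophenyl trifluoromethanesulfonate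
Conditions: BnOH (1.2 equiv), PPh3, DIAD, THF, 0 → 20 °C
Reagents that add atoms: benzyl alcohol OCc1ccccc1
Why: Mitsunobu etherification benzylates the acidic chelated phenol under neutral conditions that cannot cleave or transfer the aryl triflate.

Step 15
Reactants: 18 2-acetyl-3-(benzyloxy)-4-chlorophenyl trifluoromethanesulfonate
Product: 19 1-[2-acetyl-3-(benzyloxy)-4-chlorophenyl]propan-2-one
Conditions: isopropenyl acetate (1.5 equiv), Bu3SnOMe (1.5 equiv), PdCl2(PPh3)2 (5 mol %), LiCl (3 equiv), toluene/DMF 4:1, 100 °C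
Reagents that add atoms: isopropenyl acetate CC(=C)OC(C)=O
Why: Kosugi–Migita acetonylation as in step 3; with PPh3 as ligand, zerovalent palladium inserts into C–OTf and leaves C–Cl for step 17.

Step 16
Reactants: 19 1-[2-acetyl-3-(benzyloxy)-4-chlorophenyl]propan-2-one; 8 (1R,3R)-8-(benzyloxy)-5-bromo-1,3-dimethyl-1,2,3,4-tetrahydroisoquinoline
Product: 22 (1R,3R)-8-(benzyloxy)-5-[5-(benzyloxy)-6-chloro-4-methoxy-2-methylnaphthalen-1-yl]-1,3-dimethyl-1,2,3,4-tetrahydroisoquinoline, via diaryl ketone 20 (not isolated), via naphthol 21 (not isolated)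
Conditions: 8, 19 (1.3 equiv), Pd2(dba)3 (2.5 mol %), Xantphos (6 mol %), K3PO4 (2.5 equiv), toluene, 90 °C; then KOtBu (1.5 equiv), THF, 60 °C; then MeI (2.0 equiv), DMF, 0 °C
Reagents that add atoms: iodomethane CI
Why: Proposed new method: K3PO4 ionises only the most acidic C–H of 19 (the ArCH2C=O methylene), zerovalent palladium/Xantphos inserts into C–Br of 8 but not C–Cl of 19, and reductive elimination gives α,α‑diaryl ketone 20; KOtBu then enolises the acetyl group, which adds to the methyl ketone, and loss of water with tautomerisation gives naphthoxide 21 carrying the isoquinoline at C1'', which MeI methylates faster than the hindered secondary amine; the closest known reactions are the Buchwald–Hartwig α‑arylation of benzyl methyl ketones to 1,1‑diarylpropan‑2‑ones and the aldol aromatisation of step 7; the transient methine becomes sp2, the four stereocentres are untouched, and the C1''–C5''' axis forms as two separable atropo‑diastereomers.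

Step 17
Reactants: 22 (1R,3R)-8-(benzyloxy)-5-[5-(benzyloxy)-6-chloro-4-methoxy-2-methylnaphthalen-1-yl]-1,3-dimethyl-1,2,3,4-tetrahydroisoquinoline; 15 4-[(1R,3R)-8-(benzyloxy)-1,3-dimethyl-1,2,3,4-tetrahydroisoquinolin-5-yl]-2-bromo-8-methoxy-6-methylnaphthalen-1-ol
Product: 24 2-{5-(benzyloxy)-1-[(1R,3R)-8-(benzyloxy)-1,3-dimethyl-1,2,3,4-tetrahydroisoquinolin-5-yl]-4-methoxy-2-methylnaphthalen-6-yl}-4-[(1R,3R)-8-(benzyloxy)-1,3-dimethyl-1,2,3,4-tetrahydroisoquinolin-5-yl]-8-methoxy-6-methylnaphthalen-1-ol, via boronate 23 (not isolated)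
Conditions: 22, B2pin2 (1.2 equiv), KOAc, Pd2(dba)3/XPhos (2.5/10 mol %), 1,4-dioxane, 100 °C; then 15, K3PO4, H2O, 80 °C
Reagents that add atoms: bis(pinacolato)diboron CC1(C)OB(OC1(C)C)B1OC(C)(C)C(C)(C)O1 (its atoms stay in 23 only, none in 24)
Why: Miyaura borylation of the aryl chloride followed in the same flask by Suzuki–Miyaura coupling with the ortho‑bromonaphthol makes the central 6',6''‑bond as a directed cross‑coupling, so no homodimers arise; the bond has only two oxygen ortho substituents and forms easily.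

Step 18
Reactants: 24 the tri-O-benzyl ether named in step 17
Product: 25 2-{5-hydroxy-1-[(1R,3R)-8-hydroxy-1,3-dimethyl-1,2,3,4-tetrahydroisoquinolin-5-yl]-4-methoxy-2-methylnaphthalen-6-yl}-4-[(1R,3R)-8-hydroxy-1,3-dimethyl-1,2,3,4-tetrahydroisoquinolin-5-yl]-8-methoxy-6-methylnaphthalen-1-ol (CNP0077060.1)
Conditions: H2 (1 atm), 10% Pd/C, MeOH, 20 °C, then filtration under argon
Reagents that add atoms: none
Why: Global hydrogenolysis of the three aryl benzyl ethers; aryl methyl ethers, the naphthalenes and the C1/C3 stereocentres are unaffected under these mild conditions, and the product is the target.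

## Compound list

1 | 1-(2,6-dihydroxyphenyl)ethan-1-one | CC(=O)c1c(O)cccc1O | starting material
2 | 1-[2-(benzyloxy)-6-hydroxyphenyl]ethan-1-one | CC(=O)c1c(O)cccc1OCc1ccccc1 | intermediate
3 | 2-acetyl-3-(benzyloxy)phenyl trifluoromethanesulfonate | CC(=O)c1c(OS(=O)(=O)C(F)(F)F)cccc1OCc1ccccc1 | intermediate
4 | 1-[2-acetyl-3-(benzyloxy)phenyl]propan-2-one | CC(=O)Cc1cccc(OCc2ccccc2)c1C(C)=O | intermediate
5 | 1-{2-[(2R)-2-aminopropyl]-6-(benzyloxy)phenyl}ethan-1-one | C[C@@H](N)Cc1cccc(OCc2ccccc2)c1C(C)=O | intermediate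
6 | (3R)-8-(benzyloxy)-1,3-dimethyl-3,4-dihydroisoquinoline | C[C@@H]1Cc2cccc(OCc3ccccc3)c2C(C)=N1 | intermediate
7 | (1R,3R)-8-(benzyloxy)-1,3-dimethyl-1,2,3,4-tetrahydroisoquinoline | C[C@@H]1Cc2cccc(OCc3ccccc3)c2[C@@H](C)N1 | intermediate
8 | (1R,3R)-8-(benzyloxy)-5-bromo-1,3-dimethyl-1,2,3,4-tetrahydroisoquinoline | C[C@@H]1Cc2c(Br)ccc(OCc3ccccc3)c2[C@@H](C)N1 | intermediate
9 | 8-(benzyloxy)-3-methylnaphthalen-1-ol (formed as its potassium salt) | Cc1cc(O)c2c(OCc3ccccc3)cccc2c1 | intermediate
10 | 1-(benzyloxy)-8-methoxy-6-methylnaphthalene | COc1cc(C)cc2cccc(OCc3ccccc3)c12 | intermediate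
11 | 8-methoxy-6-methylnaphthalen-1-ol | COc1cc(C)cc2cccc(O)c12 | intermediate
12 | 4-bromo-8-methoxy-6-methylnaphthalen-1-ol | COc1cc(C)cc2c(Br)ccc(O)c12 | intermediate
13 | (1R,3R)-8-(benzyloxy)-1,3-dimethyl-5-(4,4,5,5-tetramethyl-1,3,2-dioxaborolan-2-yl)-1,2,3,4-tetrahydroisoquinoline | C[C@@H]1Cc2c(B3OC(C)(C)C(C)(C)O3)ccc(OCc3ccccc3)c2[C@@H](C)N1 | intermediate
14 | 4-[(1R,3R)-8-(benzyloxy)-1,3-dimethyl-1,2,3,4-tetrahydroisoquinolin-5-yl]-8-methoxy-6-methylnaphthalen-1-ol | COc1cc(C)cc2c(-c3ccc(OCc4ccccc4)c4c3C[C@@H](C)N[C@@H]4C)ccc(O)c12 | intermediate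
15 | 4-[(1R,3R)-8-(benzyloxy)-1,3-dimethyl-1,2,3,4-tetrahydroisoquinolin-5-yl]-2-bromo-8-methoxy-6-methylnaphthalen-1-ol | COc1cc(C)cc2c(-c3ccc(OCc4ccccc4)c4c3C[C@@H](C)N[C@@H]4C)cc(Br)c(O)c12 | intermediate
16 | 1-(3-chloro-2,6-dihydroxyphenyl)ethan-1-one | CC(=O)c1c(O)ccc(Cl)c1O | intermediate
17 | 2-acetyl-4-chloro-3-hydroxyphenyl trifluoromethanesulfonate | CC(=O)c1c(OS(=O)(=O)C(F)(F)F)ccc(Cl)c1O | intermediate
18 | 2-acetyl-3-(benzyloxy)-4-chlorophenyl trifluoromethanesulfonate | CC(=O)c1c(OS(=O)(=O)C(F)(F)F)ccc(Cl)c1OCc1ccccc1 | intermediate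
19 | 1-[2-acetyl-3-(benzyloxy)-4-chlorophenyl]propan-2-one | CC(=O)Cc1ccc(Cl)c(OCc2ccccc2)c1C(C)=O | intermediate
20 | 1-[2-acetyl-3-(benzyloxy)-4-chlorophenyl]-1-[(1R,3R)-8-(benzyloxy)-1,3-dimethyl-1,2,3,4-tetrahydroisoquinolin-5-yl]propan-2-one (both epimers at the methine) | CC(=O)C(c1ccc(Cl)c(OCc2ccccc2)c1C(C)=O)c1ccc(OCc2ccccc2)c2c1C[C@@H](C)N[C@@H]2C | intermediate
21 | 8-(benzyloxy)-4-[(1R,3R)-8-(benzyloxy)-1,3-dimethyl-1,2,3,4-tetrahydroisoquinolin-5-yl]-7-chloro-3-methylnaphthalen-1-ol (formed as its potassium salt) | Cc1cc(O)c2c(OCc3ccccc3)c(Cl)ccc2c1-c1ccc(OCc2ccccc2)c2c1C[C@@H](C)N[C@@H]2C | intermediate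
22 | (1R,3R)-8-(benzyloxy)-5-[5-(benzyloxy)-6-chloro-4-methoxy-2-methylnaphthalen-1-yl]-1,3-dimethyl-1,2,3,4-tetrahydroisoquinoline | COc1cc(C)c(-c2ccc(OCc3ccccc3)c3c2C[C@@H](C)N[C@@H]3C)c2ccc(Cl)c(OCc3ccccc3)c12 | intermediate
23 | (1R,3R)-8-(benzyloxy)-5-[5-(benzyloxy)-4-methoxy-2-methyl-6-(4,4,5,5-tetramethyl-1,3,2-dioxaborolan-2-yl)naphthalen-1-yl]-1,3-dimethyl-1,2,3,4-tetrahydroisoquinoline | COc1cc(C)c(-c2ccc(OCc3ccccc3)c3c2C[C@@H](C)N[C@@H]3C)c2ccc(B3OC(C)(C)C(C)(C)O3)c(OCc3ccccc3)c12 | intermediate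
24 | tri-O-benzyl ether of 25 (full name in step 17) | COc1cc(C)cc2c(-c3ccc(OCc4ccccc4)c4c3C[C@@H](C)N[C@@H]4C)cc(-c3ccc4c(-c5ccc(OCc6ccccc6)c6c5C[C@@H](C)N[C@@H]6C)c(C)cc(OC)c4c3OCc3ccccc3)c(O)c12 | intermediate
25 | CNP0077060.1 (full name in step 18) | COc1cc(C)cc2c(-c3ccc(O)c4c3C[C@@H](C)N[C@@H]4C)cc(-c3ccc4c(-c5ccc(O)c6c5C[C@@H](C)N[C@@H]6C)c(C)cc(OC)c4c3O)c(O)c12 | target

## Step count and risks

Total step count: 18.
Longest linear sequence: 10 steps (1 → 2 → 3 → 4 → 6 → 7 → 8 → 14 → 15 → 24 → 25; steps 1, 2, 3, 4, 5, 6, 10, 11, 17, 18).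

Most likely to fail:

Step 16. Diketone 19 may cyclise on its own before it is arylated, the doubly ortho‑hindered arylation may be slow, or the aldol may take the other direction. The fallback sets out from 19 and comes back to the route at 22. Compound 19 alone is cyclised with KOtBu (the aldol aromatisation of step 7) to 8-(benzyloxy)-7-chloro-3-methylnaphthalen-1-ol F1. NBS in MeCN brominates para to the free hydroxyl to give 8-(benzyloxy)-4-bromo-7-chloro-3-methylnaphthalen-1-ol F2. MeI/K2CO3 then gives 5-(benzyloxy)-1-bromo-6-chloro-4-methoxy-2-methylnaphthalene F3. A Suzuki–Miyaura coupling of F3 with boronate 13 (made from 8 as in step 10; PdCl2(dppf), aqueous K3PO4, which leaves C–Cl alone) gives 22. The hindered axis is then made by biaryl coupling on a finished naphthalene instead of by ring formation.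

Step 4. The enzyme may not accept the bulky, poorly soluble ortho,ortho‑disubstituted ketone. The fallback sets out from 4 and comes back at 6. (R)-tert-Butanesulfinamide with Ti(OEt)4 condenses only with the unhindered methyl ketone to give (R,E)-N-{1-[2-acetyl-3-(benzyloxy)phenyl]propan-2-ylidene}-2-methylpropane-2-sulfinamide F4. NaBH4 at −48 °C reduces it to (R)-N-{(2R)-1-[2-acetyl-3-(benzyloxy)phenyl]propan-2-yl}-2-methylpropane-2-sulfinamide F5, with the minor diastereomer removed by chromatography. HCl/MeOH removes the auxiliary and the free amine closes to 6 on neutralisation. C3 is then set by an auxiliary instead of an enzyme.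

Step 3 (the same coupling recurs in step 15). The tin‑enolate coupling is established for aryl bromides and may be sluggish with the ortho‑acyl triflate. The fallback sets out from 3 and comes back at 4. Stille allylation (allyltributylstannane, Pd(PPh3)4, LiCl, DMF) gives 1-[2-(benzyloxy)-6-(prop-2-en-1-yl)phenyl]ethan-1-one F6, and Tsuji–Wacker oxidation (PdCl2, CuCl, O2, DMF/H2O) gives 4. Applied to 18, the same two operations pass through 1-[2-(benzyloxy)-3-chloro-6-(prop-2-en-1-yl)phenyl]ethan-1-one F7 and come back at 19. The three‑carbon ketone is then built by allylation and oxidation instead of one enolate coupling.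

Further compounds
F1 | step 16 | 8-(benzyloxy)-7-chloro-3-methylnaphthalen-1-ol | Cc1cc(O)c2c(OCc3ccccc3)c(Cl)ccc2c1
F2 | step 16 | 8-(benzyloxy)-4-bromo-7-chloro-3-methylnaphthalen-1-ol | Cc1cc(O)c2c(OCc3ccccc3)c(Cl)ccc2c1Br
F3 | step 16 | 5-(benzyloxy)-1-bromo-6-chloro-4-methoxy-2-methylnaphthalene | COc1cc(C)c(Br)c2ccc(Cl)c(OCc3ccccc3)c12
F4 | step 4 | (R,E)-N-{1-[2-acetyl-3-(benzyloxy)phenyl]propan-2-ylidene}-2-methylpropane-2-sulfinamide | CC(C)(C)[S@@](=O)/N=C(\C)Cc1cccc(OCc2ccccc2)c1C(C)=O
F5 | step 4 | (R)-N-{(2R)-1-[2-acetyl-3-(benzyloxy)phenyl]propan-2-yl}-2-methylpropane-2-sulfinamide | CC(C)(C)[S@@](=O)N[C@H](C)Cc1cccc(OCc2ccccc2)c1C(C)=O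
F6 | step 3 | 1-[2-(benzyloxy)-6-(prop-2-en-1-yl)phenyl]ethan-1-one | C=CCc1cccc(OCc2ccccc2)c1C(C)=O
F7 | step 3 | 1-[2-(benzyloxy)-3-chloro-6-(prop-2-en-1-yl)phenyl]ethan-1-one | C=CCc1ccc(Cl)c(OCc2ccccc2)c1C(C)=O
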